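The target is the 31-membered lactone of 30-hydroxytriacontanoic acid: one ring holding the ester (C1 carbonyl, ring oxygen on C30) and 29 unbranched methylenes, without any stereocentre. The plan rests on the C10–C11 bond, a CH2–CH2 link nine bonds from C1 and twenty carbons from the ring oxygen. Because it lies in a featureless polymethylene stretch far from the ester, it can be made as an olefin of either geometry and then saturated. The key step closes the ring by olefin metathesis of an open-chain ester bearing two terminal vinyl groups, henicos-20-en-1-yl undec-10-enoate, and hydrogenates the new C10=C11 olefin in the same vessel with the spent ruthenium, delivering the target directly.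

Key step: step 3

Remark: the target has no stereocentre and the ring-closing olefin is erased by hydrogenation, so no stereochemical control is needed; compounds 1, 2 and 7 are taken as commercial.

Step 1
Reactants: 1 11-bromoundec-1-ene; 2 10-bromodecan-1-ol
Product: 6 henicos-20-en-1-ol, via undec-10-enylmagnesium bromide 3 (not isolated), via chloromagnesium 10-bromodecan-1-olate 4 (not isolated), via chloromagnesium henicos-20-en-1-olate 5 (not isolated)
Conditions: (a) 1, Mg, THF, 50 °C; (b) 2, MeMgCl (1.0 equiv), THF, −20 °C; (c) solution a (1.3 equiv) into b, Li2CuCl4 (3 mol %), THF, −20 °C to rt; 1 M HCl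
Reagents that add atoms: none
Why: Copper-catalysed Kochi cross-coupling of a primary alkyl Grignard reagent with a primary alkyl bromide is reliable for sp3–sp3 chain extension, and pre-forming the magnesium alkoxide with MeMgCl spares the alkenyl Grignard while the remote vinyl group and the alkoxide stay inert.

Step 2
Reactants: 6 henicos-20-en-1-ol; 7 undec-10-enoyl chloride
Product: 8 henicos-20-en-1-yl undec-10-enoate
Conditions: Et3N (1.5 equiv), DMAP (5 mol %), CH2Cl2, 0 °C to rt
Reagents that add atoms: none
Why: DMAP-catalysed acylation of a primary alcohol by an acid chloride (nucleophilic-catalysis esterification) is fast and leaves both terminal olefins untouched.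

Step 3
Reactants: 8 henicos-20-en-1-yl undec-10-enoate
Product: 10 oxacyclohentriacontan-2-one (30-triacontanolide), via oxacyclohentriacont-11-en-2-one 9 (not isolated)
Conditions: first-generation Grubbs catalyst RuCl2(PCy3)2(=CHPh) (5 mol %), CH2Cl2 (2 mM, slow addition of 8), 40 °C; then H2 (30 bar), 60 °C, same pressure vessel
Reagents that add atoms: none
Why: The ruthenium benzylidene adds to one vinyl terminus by [2+2] cycloaddition/cycloreversion through a ruthenacyclobutane, and the resulting alkylidene captures the second vinyl group intramolecularly, expelling ethylene and forming the C10=C11 bond. The closest known reaction type is ring-closing olefin metathesis of conformationally unbiased diene esters to macrolactones, run in tandem with hydrogenation, in which H2 converts the spent carbene into a ruthenium hydride (RuHCl(H2)(PCy3)2) that saturates the new disubstituted olefin. The single 31-membered ring is closed end to end by macrocyclising ring-closing metathesis with extrusion of ethylene; no other ring forms. No stereocentre is created, and the E/Z geometry of intermediate 9 is irrelevant because both isomers give the same saturated ring. The step needs ring closure to win over acyclic diene metathesis oligomerisation, which is secured by high dilution, slow addition and reversible back-biting of oligomers, and by the two unhindered terminal olefins lying nine and nineteen methylenes from the ester so that no chelate can stall the carbene. It also needs the olefins not to migrate before closure, which the first-generation catalyst at 40 °C should ensure, while the lactone is inert to the ruthenium hydride.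

Compound list
1 | 11-bromoundec-1-ene | C=CCCCCCCCCCBr | starting material
2 | 10-bromodecan-1-ol | OCCCCCCCCCCBr | starting material
3 | undec-10-enylmagnesium bromide | C=CCCCCCCCCC[Mg]Br | intermediate
4 | chloromagnesium 10-bromodecan-1-olate | Cl[Mg]OCCCCCCCCCCBr | intermediate
5 | chloromagnesium henicos-20-en-1-olate | C=CCCCCCCCCCCCCCCCCCCCO[Mg]Cl | intermediate
6 | henicos-20-en-1-ol | C=CCCCCCCCCCCCCCCCCCCCO | intermediate
7 | undec-10-enoyl chloride | C=CCCCCCCCCC(=O)Cl | starting material
8 | henicos-20-en-1-yl undec-10-enoate | C=CCCCCCCCCC(=O)OCCCCCCCCCCCCCCCCCCCC=C | intermediate
9 | oxacyclohentriacont-11-en-2-one (triacont-10-en-30-olide, E/Z mixture, geometry left undefined) | O=C1CCCCCCCCC=CCCCCCCCCCCCCCCCCCCCO1 | intermediate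
10 | oxacyclohentriacontan-2-one (30-triacontanolide) | O=C1CCCCCCCCCCCCCCCCCCCCCCCCCCCCCO1 | target

Total step count: 3
Longest linear sequence: 3 steps (1 and 2 to 6, then 8, then 10)

Steps most likely to fail

Step 3. At the dilution required, ring closure may lose to intermolecular metathesis, or a terminal olefin may migrate before closure and lead to ring-contracted homologues. The fallback forms the C10=C11 bond intermolecularly and closes the ring at the ester instead. It sets out from compound 6. Cross-metathesis with an excess of commercial undec-10-enoic acid (second-generation Grubbs catalyst RuCl2(H2IMes)(PCy3)(=CHPh), 1,4-benzoquinone, CH2Cl2, 40 °C) should give 30-hydroxytriacont-10-enoic acid F1. Hydrogenation (H2, Pd/C, THF/EtOAc) should give 30-hydroxytriacontanoic acid F2. Yamaguchi macrolactonisation (2,4,6-trichlorobenzoyl chloride, Et3N, THF; then slow addition to DMAP in toluene, 100 °C, high dilution) is expected to pass through 30-hydroxytriacontanoic 2,4,6-trichlorobenzoic anhydride F3 and to come back to the route at target 10.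

Step 1. The magnesium alkoxide 4 may aggregate or precipitate, so that the copper-catalysed coupling stalls and Grignard homocoupling or reduction of the bromide takes over. The fallback masks the hydroxyl group. It sets out from compound 2. Treatment with 3,4-dihydro-2H-pyran and PPTS (CH2Cl2, rt) should give racemic 2-[(10-bromodecyl)oxy]oxane F4. Coupling with Grignard reagent 3 (Li2CuCl4 cat., THF, −10 °C to rt) should give racemic 2-(henicos-20-en-1-yloxy)oxane F5. Acetal exchange (PPTS, MeOH, 50 °C) would release the alcohol, and the route resumes at compound 6.

Step 2. The waxy alcohol 6 may dissolve poorly in cold CH2Cl2, leaving acylation incomplete while the acid chloride is consumed by hydrolysis or ketene formation. The fallback reverses the polarity of ester formation by alkylating a carboxylate. It sets out from compound 6. Mesylation (MsCl, Et3N, CH2Cl2, 0 °C) should give henicos-20-en-1-yl methanesulfonate F6. SN2 displacement by cesium undec-10-enoate (undec-10-enoic acid, Cs2CO3, DMF, 60 °C) would come back to the route at compound 8.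

Further compounds
F1 | step 3 | 30-hydroxytriacont-10-enoic acid (E/Z mixture) | O=C(O)CCCCCCCCC=CCCCCCCCCCCCCCCCCCCCO
F2 | step 3 | 30-hydroxytriacontanoic acid | O=C(O)CCCCCCCCCCCCCCCCCCCCCCCCCCCCCO
F3 | step 3 | 30-hydroxytriacontanoic 2,4,6-trichlorobenzoic anhydride | O=C(OC(=O)c1c(Cl)cc(Cl)cc1Cl)CCCCCCCCCCCCCCCCCCCCCCCCCCCCCO
F4 | step 1 | 2-[(10-bromodecyl)oxy]oxane (racemic) | BrCCCCCCCCCCOC1CCCCO1
F5 | step 1 | 2-(henicos-20-en-1-yloxy)oxane (racemic) | C=CCCCCCCCCCCCCCCCCCCCOC1CCCCO1
F6 | step 2 | henicos-20-en-1-yl methanesulfonate | C=CCCCCCCCCCCCCCCCCCCCOS(C)(=O)=O
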